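**Plan**

- Retrosynthesis: the C-17–O and C-11–H bonds are removed first (1,4-hydroboration retron), which leaves the exocyclic diene C-17=C-8–C-9=C-11. Ring B is then opened at C-8–C-9 (palladium-catalysed enyne cycloisomerization), followed by C-11–C-12 (alkyne/allylic bromide coupling), C-9≡C-11 (Ohira–Bestmann), C-6–C-7 (allylboration), C-10–CH3 (cuprate) and ring A (Robinson-type annulation).
- Forward: ring A is built first as a cis-fused keto lactone; the lactone is re-cut into the C-6 homoallylic alcohol and the C-10 ethynyl group; the intact butenolide is attached; ring B is closed last, and no hydroxyl protecting group is used after the ketal.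
- Enabling feature: the unit C-17–C-8=C-9–C-11 of ring B is the 1,4-adduct of a 1,2-bis(alkylidene)cyclohexane, the product a 1,7-enyne (alkyne on C-10, allyl on C-6) gives on cycloisomerization. C-10 is quaternary and the vinyl group has no outer allylic hydrogen, so only this diene can form.
- Stereochemistry: C-10/C-5 from anti cuprate addition (checked by lactonization); absolute configuration from separation of diastereomeric (R,R)-hydrobenzoin ketals; C-6 from reagent-controlled allylboration; C-2 from equatorial hydride delivery to the ketone that carries an axial ethynyl group.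

Key step: step 14

Remark: compounds 3–6 are racemates whose SMILES show the enantiomer carried on, lactols 8 and 11 are anomer mixtures, and all intermediates carry the labdane numbering of the target (β = face of the C-10 methyl).

Step 1
Reactants: 1 mesityl oxide (4-methylpent-3-en-2-one); 2 ethyl 4-(benzyloxy)-3-oxobutanoate
Product: 3 ethyl 2-[(benzyloxy)methyl]-6,6-dimethyl-4-oxocyclohex-2-ene-1-carboxylate (racemic)
Conditions: ZnCl2 (0.2 equiv), toluene, reflux, Dean–Stark trap
Reagents that add atoms: none
Why: Robinson-type annulation (Michael addition of the β-keto ester to the β,β-dimethyl enone, then aldol condensation of the methyl ketone onto the more electrophilic α-alkoxy ketone), the reaction type by which acetoacetic esters and mesityl oxide give 4-oxocyclogeranates; C-5 is still labile and not yet controlled.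

Step 2
Reactants: 3 enone ester
Product: 4 ethyl 2-[(benzyloxy)methyl]-2,6,6-trimethyl-4-oxocyclohexane-1-carboxylate (CH3 trans and CH2OBn cis to CO2Et; racemic)
Conditions: Me2CuLi, Et2O, −30 to 0 °C; aq. NH4Cl
Reagents that add atoms: lithium dimethylcuprate, [Li+].C[Cu-]C
Why: Cuprate 1,4-addition to an isophorone-type enone should occur axially and anti to the C-5 ester, which sits pseudoaxial to avoid allylic strain with the C-10 substituent, so the quaternary C-10 is set with CH3 trans to C-6 and C-9 cis to C-6.

Step 3
Reactants: 4 keto ester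
Product: 6 cis-3a,7,7-trimethylhexahydro-2-benzofuran-1,5-dione (keto lactone; racemic), via hydroxy ester 5 (not isolated)
Conditions: H2 (1 atm), 10 % Pd/C, EtOAc, rt; then TsOH (cat.), toluene, 80 °C
Reagents that add atoms: none
Why: Benzyl ether hydrogenolysis followed by γ-lactonization, which is possible only for the isomer with C-9 and C-6 cis and so both proves and purifies the C-5/C-10 relationship.

Step 4
Reactants: 6 keto lactone
Product: 7 spiro ketal of the keto lactone at C-2 from (R,R)-hydrobenzoin (single diastereomer; H-5 β and C-10 CH3 β)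
Conditions: (R,R)-hydrobenzoin, TsOH (cat.), benzene, reflux, Dean–Stark trap; crystallization or chromatography to remove the other diastereomer
Reagents that add atoms: (R,R)-hydrobenzoin, O[C@H](c1ccccc1)[C@H](O)c1ccccc1
Why: Ketalization with a twofold-symmetric diol creates no new stereocentre, so racemic 6 gives just two diastereomeric ketals, 7 and its isomer from the other enantiomer of 6, which should be separable in a classical resolution that fixes the absolute configuration of C-5 and C-10 and masks the C-2 ketone for the hydride and borane steps.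

Step 5
Reactants: 7 ketal lactone
Product: 8 lactol (C-6 hemiacetal)
Conditions: i-Bu2AlH, CH2Cl2, −78 °C; aq. potassium sodium tartrate
Reagents that add atoms: none
Why: Half-reduction of a γ-lactone to the lactol at low temperature; no stereocentre of the ring is touched.

Step 6
Reactants: 8 lactol
Product: 9 (6S)-diol (C-6 homoallylic alcohol, C-9 hydroxymethyl, C-2 ketal)
Conditions: (−)-Ipc2B(allyl) (from (+)-α-pinene, excess), Et2O, −78 °C to rt; NaOH, H2O2
Reagents that add atoms: (−)-B-allyldiisopinocampheylborane, C=CCB([C@@H]1C[C@@H]2C[C@H]([C@H]1C)C2(C)C)[C@@H]1C[C@@H]2C[C@H]([C@H]1C)C2(C)C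
Why: Brown allylboration of the open hydroxy aldehyde form through a chair Zimmerman–Traxler transition state; this borane enantiomer delivers allyl to the Si face of aldehydes and should set C-6 as S under reagent control.

Step 7
Reactants: 9 diol
Product: 10 γ-lactone C-9(=O)–O-6 carrying the (6S)-allyl group (C-2 ketal)
Conditions: TEMPO (cat.), PhI(OAc)2, CH2Cl2, rt
Reagents that add atoms: none
Why: Oxoammonium oxidation is selective for the primary alcohol; the hydroxy aldehyde closes to the lactol and is oxidized on to the lactone, which raises C-9 to the carbonyl level and masks O-6 in one operation.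

Step 8
Reactants: 10 lactone
Product: 12 C-10 ethynyl (6S)-homoallylic alcohol (C-2 ketal), via lactol 11 (not isolated)
Conditions: i-Bu2AlH, CH2Cl2, −78 °C; then MeOH, K2CO3, dimethyl (1-diazo-2-oxopropyl)phosphonate, rt
Reagents that add atoms: Ohira–Bestmann reagent, COP(=O)(OC)C(=[N+]=[N-])C(C)=O
Why: Half-reduction, then Seyferth–Gilbert homologation of the lactol's open aldehyde form with the Ohira–Bestmann reagent; the aldehyde sits on quaternary C-10 and cannot epimerize, and O-6 is released as the free alcohol.

Step 9
Reactants: 12 ketal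
Product: 13 3-ethynyl-4-[(1S)-1-hydroxybut-3-en-1-yl]-3,5,5-trimethylcyclohexan-1-one (ethynyl cis to the side chain)
Conditions: 3 M HCl, THF, 50 °C
Reagents that add atoms: water, O
Why: Acid hydrolysis of the dioxolane; alkyne, alkene and secondary alcohol are inert to aqueous acid.

Step 10
Reactants: 13 hydroxy ketone
Product: 14 (2S,6S)-diol, 3-ethynyl-4-[(1S)-1-hydroxybut-3-en-1-yl]-3,5,5-trimethylcyclohexan-1-ol (ring OH cis to ethynyl)
Conditions: LiBH(s-Bu)3 (excess), THF, −78 °C; aq. work-up
Reagents that add atoms: none
Why: In the chair with the small ethynyl group axial and the C-6 chain and C-10 methyl equatorial, the axial C-4 methyl and the ethynyl group block axial attack, so the bulky hydride should enter equatorially (as with 3,3,5-trimethylcyclohexanone) and give the axial 2-OH cis to C-9.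

Step 11
Reactants: 15 1,3-dihydroxyacetone (sold as its dimer); 16 ethyl (triphenylphosphoranylidene)acetate
Product: 18 4-(hydroxymethyl)furan-2(5H)-one, via diol ester 17 (not isolated)
Conditions: CH2Cl2, rt
Reagents that add atoms: none
Why: Wittig olefination of a symmetric ketone always places one CH2OH cis to the ester, so lactonization to the butenolide is spontaneous.

Step 12
Reactants: 18 hydroxymethyl butenolide
Product: 19 4-(bromomethyl)furan-2(5H)-one
Conditions: CBr4, PPh3, CH2Cl2, 0 °C
Reagents that add atoms: carbon tetrabromide, BrC(Br)(Br)Br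
Why: Appel bromination of a primary allylic alcohol under neutral conditions that the butenolide tolerates.

Step 13
Reactants: 14 alkyne diol; 19 bromomethyl butenolide
Product: 20 skipped enyne, 4-[3-(C-10 ring)prop-2-yn-1-yl]furan-2(5H)-one bearing the (2S)-OH and the (6S)-homoallylic alcohol
Conditions: CuI (10 mol %), NaI, K2CO3, DMF, rt
Reagents that add atoms: none
Why: Copper-catalysed coupling of a terminal alkyne with a primary allylic halide (SN2 at CH2Br, since SN2′ would have to attack the lactone α-carbon); the mild carbonate base tolerates the free hydroxyls and the butenolide.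

Step 14
Reactants: 20 enyne
Product: 21 bis-exocyclic diene (cis-decalin with C-8=C-17H2 and (Z)-C-9=C-11H–C-12)
Conditions: Pd2(dba)3·CHCl3 (2.5 mol %), P(o-Tol)3 (10 mol %), AcOH (1 equiv), toluene, 60 °C
Reagents that add atoms: none
Why: Zerovalent palladium and AcOH give a palladium hydride (divalent palladium) that adds syn across the C-9≡C-11 alkyne with palladium on C-9; the alkenylpalladium inserts the C-8=C-17 vinyl group to form the C-8–C-9 bond, and β-hydride elimination of H-8 from the C-17 alkylpalladium releases the diene and the hydride. The closest known reaction type is the palladium-catalysed cycloisomerization of 1,6- and 1,7-enynes to 1,2-bis(alkylidene)cycloalkanes. Ring B closes in the 6-exo-trig mode (exo also with respect to the alkyne). No stereocentre is formed; the (Z) geometry of C-9=C-11 follows from syn hydropalladation and insertion with retention at C-9, and C-2, C-5, C-6 and C-10 are spectators. The step needs palladium on C-9 and a single elimination path: hydropalladation is reversible and only the C-9 palladium species has the vinyl group within reach on the cis C-10/C-5 substituents of ring A, C-10 is quaternary so this species has no β-hydrogen on that side, and H-8 is the only hydrogen β to palladium after insertion. The electron-poor, trisubstituted butenolide alkene is 1,4 to the alkyne, too close for a strain-free insertion, and should stay out.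

Step 15
Reactants: 21 diene
Product: 23 target (2S,5R,6S,10S)-2,6,17-trihydroxylabda-8,13-dien-15,16-olide, via allylboronate 22 (not isolated)
Conditions: Ni(cod)2 (5 mol %), PCy3 (5 mol %), HBpin (4 equiv), toluene, rt; then NaBO3·4H2O, THF/H2O, rt
Reagents that add atoms: pinacolborane, CC1(C)OBOC1(C)C; sodium perborate, [Na+].[O-]OB=O
Why: Nickel-catalysed 1,4-hydroboration of an s-cis-locked 1,3-diene should place boron on the unsubstituted terminus C-17 and hydrogen on C-11, giving the tetrasubstituted C-8=C-9 alkene; perborate then oxidizes the allylboronate to the C-17 alcohol and hydrolyses any borate esters formed at the free hydroxyls (22 is drawn with them free).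

**Compound list**

1 | mesityl oxide | CC(C)=CC(C)=O | starting material
2 | ethyl 4-(benzyloxy)-3-oxobutanoate | CCOC(=O)CC(=O)COCc1ccccc1 | starting material
3 | ethyl 2-[(benzyloxy)methyl]-6,6-dimethyl-4-oxocyclohex-2-ene-1-carboxylate (racemic) | CC1(C)CC(=O)C=C(COCc2ccccc2)C1C(=O)OCC | intermediate
4 | ethyl 2-[(benzyloxy)methyl]-2,6,6-trimethyl-4-oxocyclohexane-1-carboxylate, CH3 trans and CH2OBn cis to CO2Et (racemic) | CC1(C)CC(=O)C[C@](C)(COCc2ccccc2)[C@@H]1C(=O)OCC | intermediate
5 | ethyl 2-(hydroxymethyl)-2,6,6-trimethyl-4-oxocyclohexane-1-carboxylate, CH2OH cis to CO2Et (racemic) | CC1(C)CC(=O)C[C@](C)(CO)[C@@H]1C(=O)OCC | intermediate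
6 | cis-3a,7,7-trimethylhexahydro-2-benzofuran-1,5-dione (keto lactone, racemic) | CC1(C)CC(=O)C[C@]2(C)COC(=O)[C@H]12 | intermediate
7 | (R,R)-hydrobenzoin spiro ketal (C-2) of the keto lactone, diastereomer with H-5 β and C-10 CH3 β | CC1(C)CC2(O[C@H](c3ccccc3)[C@@H](c3ccccc3)O2)C[C@]4(C)COC(=O)[C@H]14 | intermediate
8 | lactol of 7 (C-6 hemiacetal, anomer mixture) | CC1(C)CC2(O[C@H](c3ccccc3)[C@@H](c3ccccc3)O2)C[C@]4(C)COC(O)[C@H]14 | intermediate
9 | (6S)-diol: C-6 homoallylic alcohol, C-9 hydroxymethyl, C-2 ketal | CC1(C)CC2(O[C@H](c3ccccc3)[C@@H](c3ccccc3)O2)C[C@](C)(CO)[C@@H]1[C@@H](O)CC=C | intermediate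
10 | γ-lactone C-9(=O)–O-6 with (6S)-allyl group, C-2 ketal | CC1(C)CC2(O[C@H](c3ccccc3)[C@@H](c3ccccc3)O2)C[C@]4(C)C(=O)O[C@@H](CC=C)[C@H]14 | intermediate
11 | lactol of 10 (C-9 hemiacetal, anomer mixture) | CC1(C)CC2(O[C@H](c3ccccc3)[C@@H](c3ccccc3)O2)C[C@]4(C)C(O)O[C@@H](CC=C)[C@H]14 | intermediate
12 | C-10 ethynyl (6S)-homoallylic alcohol, C-2 ketal | CC1(C)CC2(O[C@H](c3ccccc3)[C@@H](c3ccccc3)O2)C[C@](C)(C#C)[C@@H]1[C@@H](O)CC=C | intermediate
13 | 3-ethynyl-4-[(1S)-1-hydroxybut-3-en-1-yl]-3,5,5-trimethylcyclohexan-1-one (ethynyl cis to side chain) | CC1(C)CC(=O)C[C@](C)(C#C)[C@@H]1[C@@H](O)CC=C | intermediate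
14 | (2S,6S)-diol: 3-ethynyl-4-[(1S)-1-hydroxybut-3-en-1-yl]-3,5,5-trimethylcyclohexan-1-ol (ring OH cis to ethynyl) | CC1(C)C[C@H](O)C[C@](C)(C#C)[C@@H]1[C@@H](O)CC=C | intermediate
15 | 1,3-dihydroxyacetone | OCC(=O)CO | starting material
16 | ethyl (triphenylphosphoranylidene)acetate | CCOC(=O)C=P(c1ccccc1)(c1ccccc1)c1ccccc1 | starting material
17 | ethyl 4-hydroxy-3-(hydroxymethyl)but-2-enoate | CCOC(=O)C=C(CO)CO | intermediate
18 | 4-(hydroxymethyl)furan-2(5H)-one | OCC1=CC(=O)OC1 | intermediate
19 | 4-(bromomethyl)furan-2(5H)-one | BrCC1=CC(=O)OC1 | intermediate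
20 | skipped enyne: 14 joined at the alkyne terminus to the butenolide CH2 | CC1(C)C[C@H](O)C[C@](C)(C#CCC2=CC(=O)OC2)[C@@H]1[C@@H](O)CC=C | intermediate
21 | cis-decalin diene with C-8=C-17H2 and (Z)-C-9=C-11 | CC1(C)C[C@H](O)C[C@]2(C)/C(=C\CC3=CC(=O)OC3)C(=C)C[C@H](O)[C@H]12 | intermediate
22 | C-17 pinacol allylboronate with C-8=C-9 | CC1(C)C[C@H](O)C[C@]2(C)C(CCC3=CC(=O)OC3)=C(CB4OC(C)(C)C(C)(C)O4)C[C@H](O)[C@H]12 | intermediate
23 | (2S,5R,6S,10S)-2,6,17-trihydroxylabda-8,13-dien-15,16-olide (cis-fused) | CC1(C)C[C@H](O)C[C@]2(C)C(CCC3=CC(=O)OC3)=C(CO)C[C@H](O)[C@H]12 | target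

**Totals and risks**

Total step count: 15. Longest linear sequence: 13 steps (steps 1–10 and 13–15); steps 11–12 make the butenolide fragment.

Steps most likely to fail:

1. Step 14. Hydropalladation of the hindered internal alkyne may be slow or may place palladium on C-11, so that β-hydride loss from the doubly activated C-12 (allene formation) or palladium-hydride isomerization of the allyl group runs ahead of ring closure. Fallback: start the ring closure by oxidative addition instead of hydride addition. From lactol 8, a chiral B-(2-bromoallyl)borane (made from (2-bromoallyl)tributylstannane and the enantiomer of the 1,2-diphenylethylenediamine-derived bis(toluenesulfonyl) bromoborane that attacks the Si face) should give the 2-bromoallyl diol F1. The operations of steps 7–10 and 13 are then repeated on the bromo series: lactone F2, lactol F3, alkyne F4, ketone F5, diol F6 and bromo enyne F7. Pd(PPh3)4, HCO2Na, DMF, 80 °C should then bring about oxidative addition into the vinyl bromide, 6-exo-dig syn-carbopalladation of the alkyne and hydride capture from formate. This returns to diene 21 with the same (Z) geometry.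

2. Step 15. The zerovalent nickel catalyst may be tied up by the butenolide or reduce it, and the free hydroxyls consume borane, so that 1,2-addition or no addition results. Fallback: from diene 21, hydroxyl-directed epoxidation of the C-8=C-17 methylene (VO(acac)2, t-BuOOH; O-6 is homoallylic) should give the spiro vinyl epoxide F8 with the oxygen on the face of the 6-OH. SmI2 in THF/MeOH at −90 °C should then open it reductively with allylic transposition (electron transfer, C-8–O cleavage, protonation at C-11). This arrives directly at target 23.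

3. Step 6. The bulky borane may add too slowly to the neopentyl-type aldehyde hidden in the lactol, or the neighbouring C-5 centre may erode the facial selectivity. Fallback: from lactol 8, a slimmer, catalyst-controlled propargylation (allenylboronic acid pinacol ester with the enantiomer of a chiral BINOL-derived phosphoric acid that gives the 6S carbinol) should give the homopropargylic diol F9. Partial hydrogenation (H2, Pd/CaCO3 poisoned with Pb(OAc)2, quinoline) then returns to diol 9.

**Further compounds**

F1 | step 14 | (6S)-2-bromoallyl diol, C-2 ketal | CC1(C)CC2(O[C@H](c3ccccc3)[C@@H](c3ccccc3)O2)C[C@](C)(CO)[C@@H]1[C@@H](O)CC(Br)=C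
F2 | step 14 | γ-lactone C-9(=O)–O-6 with 2-bromoallyl group, C-2 ketal | CC1(C)CC2(O[C@H](c3ccccc3)[C@@H](c3ccccc3)O2)C[C@]4(C)C(=O)O[C@@H](CC(Br)=C)[C@H]14
F3 | step 14 | lactol of F2 (anomer mixture) | CC1(C)CC2(O[C@H](c3ccccc3)[C@@H](c3ccccc3)O2)C[C@]4(C)C(O)O[C@@H](CC(Br)=C)[C@H]14
F4 | step 14 | C-10 ethynyl 2-bromoallyl carbinol, C-2 ketal | CC1(C)CC2(O[C@H](c3ccccc3)[C@@H](c3ccccc3)O2)C[C@](C)(C#C)[C@@H]1[C@@H](O)CC(Br)=C
F5 | step 14 | bromo analogue of ketone 13 | CC1(C)CC(=O)C[C@](C)(C#C)[C@@H]1[C@@H](O)CC(Br)=C
F6 | step 14 | bromo analogue of diol 14 | CC1(C)C[C@H](O)C[C@](C)(C#C)[C@@H]1[C@@H](O)CC(Br)=C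
F7 | step 14 | bromo analogue of enyne 20 | CC1(C)C[C@H](O)C[C@](C)(C#CCC2=CC(=O)OC2)[C@@H]1[C@@H](O)CC(Br)=C
F8 | step 15 | spiro vinyl epoxide at C-8/C-17 of diene 21, oxygen on the face of the 6-OH | CC1(C)C[C@H](O)C[C@]2(C)/C(=C\CC3=CC(=O)OC3)[C@@]4(CO4)C[C@H](O)[C@H]12
F9 | step 6 | (6S)-homopropargylic diol, C-2 ketal | CC1(C)CC2(O[C@H](c3ccccc3)[C@@H](c3ccccc3)O2)C[C@](C)(CO)[C@@H]1[C@@H](O)CC#C
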